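Compound numbers are those of the steps and the compound list; eremophilane numbering is used for positions (ring A = C1–C5, C10; ring B = C5–C10; C14 = methyl on C5, C15 = methyl on C4, C11–C13 = isopropenyl on C7).

## Analysis of the target

Target 23 is a trans-fused eremophilane decalin with seven stereocentres (C3, C4, C5, C7, C8, C9, C10) and two (Z)-hex-2-enoate esters on O3 and O9. On ring A the C14 and C15 methyls are cis (both β), H10 is α and therefore trans to C14, and the C3 acyloxy group is α, equatorial and trans to C15. On ring B the C7 isopropenyl (equatorial), the free C8 hydroxyl (axial) and the C9 acyloxy group (equatorial) are all α, so O8 is cis to both neighbours and is the only axial group of the triad. Sensitive groups are the two Z-enoates (isomerisation, conjugate addition), the isopropenyl group (acid, hydrogenation) and a free hydroxyl next to an ester (acyl migration). The hard points are the quaternary C5 between two stereocentres, the all-cis C7–C8–C9 array with its axial hydroxyl, and telling three secondary hydroxyls apart at the end. The strategy rests on the C7 isopropenyl group standing next to the C8 hydroxyl in ring B: this is the retron of a carbonyl-ene reaction between a C8 aldehyde and a prenyl group (C6–C7=C11) carried by C5.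

## Retrosynthetic reasoning

**Ester C–O bonds.** Target 23 is cut at the two acyl–oxygen bonds to triol 20 and acid 21. The Z-alkenes are carried as alkynes (bis-ynoate 22) so that no Z-enoate has to survive an acylation; the last step is then a cis semihydrogenation. Acylation has to pick the two equatorial hydroxyls (O3, O9) over the axial O8.

**Protecting groups.** Triol 20 comes from diol 19 and this from 18 by removal of a silyl ether at O3 and a 4-methoxybenzyl ether at O9. The benzyl-type ether at O9 is chosen because it must act as a donor for zinc in the key step; the silyl ether at O3 must not.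

**C7–C8 bond (key disconnection).** Cutting C7–C8 of 18 as a retro-ene opens ring B and leads to aldehyde 17. This removes two stereocentres (C7, C8) and the isopropenyl group in one move and leaves a monocyclic precursor. Forward, a chelating zinc halide must close the ring through a chair and place O8 cis to O9.

**C8–C9 bond.** Aldehyde 17 is traced through dithiane 16 and carbinol 15 to aldehyde 12 and 1,3-dithiane 13 (as its anion 14). Cutting here lets the C9 stereocentre arise by Felkin–Anh addition next to the quaternary C5, and the masked formyl group survives etherification.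

**C10–H and C9–O bonds.** Aldehyde 12 comes from alcohol 11, and 11 from hydroboration of the exocyclic alkene of diene 9 (through borane 10). The axial C5 methyl shields one face, so H10 can be set kinetically; this matters because equilibration next to a quaternary centre would not reliably favour one C10 epimer.

**C10=C9 bond.** Diene 9 is the methylenation product of ketone 8.

**C4–C15 and C5–C6 bonds.** Ketone 8 is cut at both bonds to enone 6: conjugate addition of a methylcopper reagent gives enolate 7, which is prenylated in the same flask. The trans C3/C4 pair is made kinetically, by addition anti to the C3 silyloxy group. It is not left to equilibration next to a carbonyl, where an axial β-oxygen costs too little to give a dependable preference. The cis C14/C15 pair follows from alkylation anti to the new methyl.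

**C5–C14 bond.** Enone 6 comes from iodoenone 5 by cross-coupling, and 5 from enone 4 by α-iodination.

**C3 stereocentre.** Enone 4 goes back through silyl ether 3 and allylic alcohol 2 to the achiral enone ketal 1; an enantioselective carbonyl reduction sets C3, the only stereocentre that needs a chiral reagent.

## Alternatives that were turned down

**Alternative 1:** Intramolecular Diels–Alder. Disconnection of C5–C10 and C6–C7 leads to the acyclic trienal A1, whose 2-substituted acrolein unit (C5=C6) would add to the tethered silyloxydiene (C7=C8–C9=C10) to give decalin A2, closing both rings at once. In its favour: two rings, the quaternary C5 and C10 in one step from a precursor with only two stereocentres, and on that point it is stronger than the chosen route. Against it: with the activating group and the tether on the same dienophile carbon, the endo/exo preference that decides cis or trans fusion is weak, and facial control rests only on C3/C4. A2 also carries C14 as a formyl group to be deoxygenated, and none of the ring B problems is solved: C9 oxygenation, the C7 isopropenyl group next to a C8 ketone (where it tends to slip into conjugation) and reduction of C8 to the axial alcohol all remain. The chosen strategy spends more steps on the precursor but closes ring B with C7, C8 and the isopropenyl group already correct.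

**Alternative 2:** Quinone Diels–Alder. Disconnection of C4–C5 and C1–C10 leads to quinone A3 and diene A4, which would give the cis-fused endo adduct A5. In its favour: the bicyclic core with the quaternary C5 arises in one step from two small achiral partners, and a chiral Lewis acid could supply the absolute configuration; no other approach is as short up to the decalin. Against it: in the endo adduct C15 ends cis to the C6 carbonyl, hence trans to C14, and the ring fusion is cis, so both C4 and C10 must later be inverted by enolisation. The oxidation pattern is also far from the target: the C6 ketone must be removed, the C3 ketone reduced to the equatorial alcohol against the 1,3-diaxial C14 methyl, the C8/C9 oxygens converted into a cis-diol, and the isopropenyl group introduced at C7. The long redox tail outweighs the short start; the chosen route has four steps after ring closure.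

**Alternative 3:** Hydrogen-atom-transfer radical cyclisation. Disconnection of C5–C6 leads to A6, a ring A exocyclic alkene (C5=C14) carrying a C8 vinyl ketone; iron-catalysed hydrogen-atom transfer to C14 would give a tertiary C5 radical that adds to C6 (6-endo) and forms ketone A7. In its favour: the quaternary C5 is created in the key step under mild, tolerant conditions without any enolate alkylation, which is a real advantage over the chosen route. Against it: the planar C5 radical can cyclise on either face, so the cis C14/C15 relationship and the trans ring fusion are not secured by any strong element. A7 also lacks the isopropenyl group, which would have to be introduced α to the C8 ketone (with the risk of conjugation to an isopropylidene) before C8 is reduced to the axial alcohol. The chosen strategy sets C5 earlier under anti-to-methyl control and obtains the isopropenyl group and the C8 hydroxyl from the ring closure itself, without a C8 carbonyl.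

Key step: step 13

Assumption: enone ketal 1 is taken as a catalogue compound (it is one dehydrogenation away from 1,4-cyclohexanedione monoethylene ketal).

Step 1
Reactants: 1 1,4-dioxaspiro[4.5]dec-6-en-8-one
Product: 2 (8R)-1,4-dioxaspiro[4.5]dec-6-en-8-ol
Conditions: (S)-2-methyl-CBS-oxazaborolidine (10 mol%), BH3·SMe2, THF, −20 °C; MeOH
Reagents that add atoms: none
Why: Corey–Bakshi–Shibata reduction of a cyclic enone (1,2-reduction); with the alkenyl/ketal side as the large group the (S)-catalyst should give the 8R carbinol, which becomes C3 of the target.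

Step 2
Reactants: 2 (8R)-1,4-dioxaspiro[4.5]dec-6-en-8-ol
Product: 3 tert-butyl{[(8R)-1,4-dioxaspiro[4.5]dec-6-en-8-yl]oxy}dimethylsilane
Conditions: TBSCl, imidazole, DMF, rt
Reagents that add atoms: tert-butyldimethylsilyl chloride, CC(C)(C)[Si](C)(C)Cl
Why: Standard silylation of a secondary allylic alcohol; the silyl ether is kept until step 15.

Step 3
Reactants: 3 tert-butyl{[(8R)-1,4-dioxaspiro[4.5]dec-6-en-8-yl]oxy}dimethylsilane
Product: 4 (4R)-4-[(tert-butyldimethylsilyl)oxy]cyclohex-2-en-1-one
Conditions: PPTS (cat.), acetone/H2O (10:1), 50 °C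
Reagents that add atoms: water, O
Why: Acid-catalysed ketal hydrolysis; the secondary silyl ether tolerates PPTS and the stereocentre is γ to the new carbonyl, so it is not enolisable.

Step 4
Reactants: 4 (4R)-4-[(tert-butyldimethylsilyl)oxy]cyclohex-2-en-1-one
Product: 5 (4R)-4-[(tert-butyldimethylsilyl)oxy]-2-iodocyclohex-2-en-1-one
Conditions: I2, pyridine/CH2Cl2 (1:1), 0 °C → rt
Reagents that add atoms: iodine, II
Why: Johnson α-iodination of an enone (conjugate addition of pyridine, iodination of the enolate, elimination); the silyloxy stereocentre is not touched.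

Step 5
Reactants: 5 (4R)-4-[(tert-butyldimethylsilyl)oxy]-2-iodocyclohex-2-en-1-one
Product: 6 (4R)-4-[(tert-butyldimethylsilyl)oxy]-2-methylcyclohex-2-en-1-one
Conditions: Me2Zn, Pd(dppf)Cl2 (5 mol%), THF, 50 °C
Reagents that add atoms: dimethylzinc, C[Zn]C
Why: Negishi cross-coupling of an α-iodoenone installs the future C14 methyl; dimethylzinc does not add to the enone without a copper or nickel catalyst.

Step 6
Reactants: 6 (4R)-4-[(tert-butyldimethylsilyl)oxy]-2-methylcyclohex-2-en-1-one
Product: 8 (2R,3R,4R)-4-[(tert-butyldimethylsilyl)oxy]-2,3-dimethyl-2-(3-methylbut-2-en-1-yl)cyclohexan-1-one, via lithium enolate 7 (not isolated)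
Conditions: Me2CuLi (from CuI, MeLi), Et2O, −78 → −20 °C; then HMPA, prenyl bromide, −20 °C → rt
Reagents that add atoms: lithium dimethylcuprate, [Li+].C[Cu-]C; 1-bromo-3-methylbut-2-ene, CC(C)=CCBr
Why: Gilman conjugate addition followed by enolate C-alkylation; the methyl group enters C4 anti to the C3 silyloxy group (trans C3/C4). The regiodefined enolate 7 is then prenylated at C5 anti to the new C4 methyl, which allylic strain with the C5 methyl holds pseudoaxial; this gives the quaternary centre with C14 and C15 cis.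

Step 7
Reactants: 8 (2R,3R,4R)-4-[(tert-butyldimethylsilyl)oxy]-2,3-dimethyl-2-(3-methylbut-2-en-1-yl)cyclohexan-1-one
Product: 9 tert-butyl{[(1R,2R,3R)-2,3-dimethyl-3-(3-methylbut-2-en-1-yl)-4-methylidenecyclohexyl]oxy}dimethylsilane
Conditions: Ph3PCH3Br, KOt-Bu, toluene, 90 °C
Reagents that add atoms: methyltriphenylphosphonium bromide, C[P+](c1ccccc1)(c1ccccc1)c1ccccc1.[Br-]
Why: Wittig methylenation under the forcing conditions used for hindered, enolisable ketones; no stereocentre is at risk since C5 is quaternary.

Step 8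
Reactants: 9 tert-butyl{[(1R,2R,3R)-2,3-dimethyl-3-(3-methylbut-2-en-1-yl)-4-methylidenecyclohexyl]oxy}dimethylsilane
Product: 11 [(1R,2S,3R,4R)-4-[(tert-butyldimethylsilyl)oxy]-2,3-dimethyl-2-(3-methylbut-2-en-1-yl)cyclohexyl]methanol, via alkylborane 10 (not isolated)
Conditions: 9-BBN, THF, 0 °C → rt; then NaOH, H2O2, 0 °C → rt
Reagents that add atoms: 9-borabicyclo[3.3.1]nonane, B1C2CCCC1CCC2 (boron of 10); hydrogen peroxide, OO (hydroxyl oxygen of 11)
Why: Brown hydroboration–oxidation; 9-BBN reacts with the 1,1-disubstituted exocyclic alkene far faster than with the trisubstituted prenyl alkene. Hydrogen is delivered to C10 on the α face, opposite the axial C5 methyl, so H10 ends α and C9 equatorial.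

Step 9
Reactants: 11 [(1R,2S,3R,4R)-4-[(tert-butyldimethylsilyl)oxy]-2,3-dimethyl-2-(3-methylbut-2-en-1-yl)cyclohexyl]methanol
Product: 12 (1R,2R,3R,4R)-4-[(tert-butyldimethylsilyl)oxy]-2,3-dimethyl-2-(3-methylbut-2-en-1-yl)cyclohexane-1-carbaldehyde
Conditions: (n-Pr4N)RuO4 (5 mol%), NMO, 4 Å MS, CH2Cl2, rt
Reagents that add atoms: none
Why: Ley–Griffith oxidation of a primary alcohol under neutral conditions, chosen so that the now enolisable C10 is not epimerised; alkene and silyl ether are inert.

Step 10
Reactants: 12 (1R,2R,3R,4R)-4-[(tert-butyldimethylsilyl)oxy]-2,3-dimethyl-2-(3-methylbut-2-en-1-yl)cyclohexane-1-carbaldehyde; 13 1,3-dithiane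
Product: 15 (S)-[(1R,2R,3R,4R)-4-[(tert-butyldimethylsilyl)oxy]-2,3-dimethyl-2-(3-methylbut-2-en-1-yl)cyclohexyl](1,3-dithian-2-yl)methanol, via 2-lithio-1,3-dithiane 14 (not isolated)
Conditions: 13, n-BuLi, THF, −30 °C; then 12, −78 °C
Reagents that add atoms: none
Why: Corey–Seebach addition of a formyl anion equivalent; Felkin–Anh attack anti to the quaternary C5 (large group), passing H10, should give the 9S carbinol, whose oxygen is equatorial (9α) once ring B exists.

Step 11
Reactants: 15 (S)-[(1R,2R,3R,4R)-4-[(tert-butyldimethylsilyl)oxy]-2,3-dimethyl-2-(3-methylbut-2-en-1-yl)cyclohexyl](1,3-dithian-2-yl)methanol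
Product: 16 2-{(S)-[(1R,2R,3R,4R)-4-[(tert-butyldimethylsilyl)oxy]-2,3-dimethyl-2-(3-methylbut-2-en-1-yl)cyclohexyl][(4-methoxyphenyl)methoxy]methyl}-1,3-dithiane
Conditions: NaH, PMBCl, n-Bu4NI (cat.), DMF, 0 °C → rt
Reagents that add atoms: 4-methoxybenzyl chloride, COc1ccc(CCl)cc1
Why: Williamson etherification; NaH does not deprotonate the dithiane C–H, and the benzyl-type ether is the zinc-binding group needed in step 13.

Step 12
Reactants: 16 2-{(S)-[(1R,2R,3R,4R)-4-[(tert-butyldimethylsilyl)oxy]-2,3-dimethyl-2-(3-methylbut-2-en-1-yl)cyclohexyl][(4-methoxyphenyl)methoxy]methyl}-1,3-dithiane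
Product: 17 (2S)-2-[(1R,2R,3R,4R)-4-[(tert-butyldimethylsilyl)oxy]-2,3-dimethyl-2-(3-methylbut-2-en-1-yl)cyclohexyl]-2-[(4-methoxyphenyl)methoxy]acetaldehyde
Conditions: MeI, CaCO3, MeCN/H2O (9:1), 45 °C
Reagents that add atoms: water, O
Why: Alkylative dithiane hydrolysis; it is non-oxidative, so the prenyl alkene and the 4-methoxybenzyl ether survive, and the buffered medium protects the α-alkoxy aldehyde from epimerisation at C9.

Step 13
Reactants: 17 (2S)-2-[(1R,2R,3R,4R)-4-[(tert-butyldimethylsilyl)oxy]-2,3-dimethyl-2-(3-methylbut-2-en-1-yl)cyclohexyl]-2-[(4-methoxyphenyl)methoxy]acetaldehyde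
Product: 18 (1S,2R,3S,4aR,5R,6R,8aR)-6-[(tert-butyldimethylsilyl)oxy]-1-[(4-methoxyphenyl)methoxy]-4a,5-dimethyl-3-(prop-1-en-2-yl)decahydronaphthalen-2-ol (3-O-silyl-9-O-(4-methoxybenzyl) eremophil-11-ene-3α,8α,9α-triol)
Conditions: ZnBr2 (2.5 equiv), CH2Cl2, −20 → 0 °C
Reagents that add atoms: none
Why: ZnBr2 binds the C8 aldehyde oxygen together with the C9 ether oxygen; C7 of the prenyl group then attacks C8 while a hydrogen of a C11 methyl passes to O8, either in concert or through a tertiary C11 cation. The closest known reaction is the Lewis-acid carbonyl-ene cyclisation of 7-methyloct-6-enals (citronellal to isopulegol). Ring B closes by C7–C8 bond formation as a six-membered ring, exo to both the carbonyl and the alkene (6-exo-trig), through a chair that is necessarily trans-fused because C6 and C9 are both equatorial on ring A. At C7 the forming isopropenyl group takes the equatorial α position, since the axial one would be syn-diaxial to the C5 methyl. At C8 the five-membered zinc chelate holds O8=C8–C9–O9 near syn-periplanar, and the tether through C10 lets C7 reach only the carbonyl face on the C10 side, so O8 ends cis to the equatorial O9 and therefore axial (α). The step needs this chelated path to outrun the open one that would leave O8 equatorial; the benzyl-type ether at C9 is a good donor for zinc, CH2Cl2 does not compete for the metal, and the C3 silyl ether does not chelate. The silyl and 4-methoxybenzyl ethers should tolerate ZnBr2 at or below 0 °C.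

Step 14
Reactants: 18 (1S,2R,3S,4aR,5R,6R,8aR)-6-[(tert-butyldimethylsilyl)oxy]-1-[(4-methoxyphenyl)methoxy]-4a,5-dimethyl-3-(prop-1-en-2-yl)decahydronaphthalen-2-ol
Product: 19 (1S,2R,3S,4aR,5R,6R,8aR)-6-[(tert-butyldimethylsilyl)oxy]-4a,5-dimethyl-3-(prop-1-en-2-yl)decahydronaphthalene-1,2-diol
Conditions: DDQ, CH2Cl2/pH 7 buffer (10:1), 0 °C → rt
Reagents that add atoms: none
Why: Oxidative cleavage of the 4-methoxybenzyl ether; the isopropenyl group and the silyl ether are inert to DDQ. Any 8,9-(4-methoxybenzylidene) acetal formed by capture of the oxocarbenium ion by O8 would be hydrolysed under the acidic conditions of step 15.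

Step 15
Reactants: 19 (1S,2R,3S,4aR,5R,6R,8aR)-6-[(tert-butyldimethylsilyl)oxy]-4a,5-dimethyl-3-(prop-1-en-2-yl)decahydronaphthalene-1,2-diol
Product: 20 (1S,2R,3S,4aR,5R,6R,8aR)-4a,5-dimethyl-3-(prop-1-en-2-yl)decahydronaphthalene-1,2,6-triol (eremophil-11-ene-3α,8α,9α-triol)
Conditions: HF (48% aq.), MeCN, 0 °C → rt
Reagents that add atoms: none
Why: Fluoride/acid desilylation of the secondary silyl ether; the conditions are too mild to isomerise or hydrate the isopropenyl group.

Step 16
Reactants: 20 (1S,2R,3S,4aR,5R,6R,8aR)-4a,5-dimethyl-3-(prop-1-en-2-yl)decahydronaphthalene-1,2,6-triol; 21 hex-2-ynoic acid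
Product: 22 (1S,2R,3S,4aR,5R,6R,8aR)-2-hydroxy-4a,5-dimethyl-3-(prop-1-en-2-yl)decahydronaphthalene-1,6-diyl di(hex-2-ynoate)
Conditions: 21 (2.3 equiv), DIC, DMAP (cat.), CH2Cl2, −20 → 0 °C
Reagents that add atoms: none
Why: Steglich esterification; the equatorial O3 and O9 hydroxyls should be acylated ahead of the axial O8 hydroxyl, which is flanked by C7 and C9 substituents and has two syn-axial hydrogens. Within the 8,9-pair the equatorial ester is also the more stable one, so any acyl migration works in the wanted direction.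

Step 17
Reactants: 22 (1S,2R,3S,4aR,5R,6R,8aR)-2-hydroxy-4a,5-dimethyl-3-(prop-1-en-2-yl)decahydronaphthalene-1,6-diyl di(hex-2-ynoate)
Product: 23 (1S,2R,3S,4aR,5R,6R,8aR)-2-hydroxy-4a,5-dimethyl-3-(prop-1-en-2-yl)decahydronaphthalene-1,6-diyl bis[(2Z)-hex-2-enoate] (CNP0420276.1)
Conditions: H2 (1 atm), Pd/CaCO3 poisoned with Pb(OAc)2 (Lindlar catalyst), quinoline, EtOAc, rt
Reagents that add atoms: none
Why: Lindlar semihydrogenation adds hydrogen cis to both ynoates to give the Z-enoates; the 1,1-disubstituted isopropenyl alkene is reduced much more slowly, and the reaction is stopped after two equivalents of hydrogen.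

## Compound list

1 | 1,4-dioxaspiro[4.5]dec-6-en-8-one | O=C1C=CC2(CC1)OCCO2 | starting material
2 | (8R)-1,4-dioxaspiro[4.5]dec-6-en-8-ol | C1=C[C@H](O)CCC12OCCO2 | intermediate
3 | tert-butyl{[(8R)-1,4-dioxaspiro[4.5]dec-6-en-8-yl]oxy}dimethylsilane | C1=C[C@H](O[Si](C)(C)C(C)(C)C)CCC12OCCO2 | intermediate
4 | (4R)-4-[(tert-butyldimethylsilyl)oxy]cyclohex-2-en-1-one | O=C1C=C[C@H](O[Si](C)(C)C(C)(C)C)CC1 | intermediate
5 | (4R)-4-[(tert-butyldimethylsilyl)oxy]-2-iodocyclohex-2-en-1-one | O=C1C(I)=C[C@H](O[Si](C)(C)C(C)(C)C)CC1 | intermediate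
6 | (4R)-4-[(tert-butyldimethylsilyl)oxy]-2-methylcyclohex-2-en-1-one | CC1=C[C@H](O[Si](C)(C)C(C)(C)C)CCC1=O | intermediate
7 | lithium (3R,4R)-4-[(tert-butyldimethylsilyl)oxy]-2,3-dimethylcyclohex-1-en-1-olate | [Li]OC1=C(C)[C@@H](C)[C@H](O[Si](C)(C)C(C)(C)C)CC1 | intermediate
8 | (2R,3R,4R)-4-[(tert-butyldimethylsilyl)oxy]-2,3-dimethyl-2-(3-methylbut-2-en-1-yl)cyclohexan-1-one | CC(C)=CC[C@]1(C)[C@@H](C)[C@H](O[Si](C)(C)C(C)(C)C)CCC1=O | intermediate
9 | tert-butyl{[(1R,2R,3R)-2,3-dimethyl-3-(3-methylbut-2-en-1-yl)-4-methylidenecyclohexyl]oxy}dimethylsilane | CC(C)=CC[C@]1(C)[C@@H](C)[C@H](O[Si](C)(C)C(C)(C)C)CCC1=C | intermediate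
10 | 9-{[(1R,2S,3R,4R)-4-[(tert-butyldimethylsilyl)oxy]-2,3-dimethyl-2-(3-methylbut-2-en-1-yl)cyclohexyl]methyl}-9-borabicyclo[3.3.1]nonane | CC(C)=CC[C@]1(C)[C@@H](C)[C@H](O[Si](C)(C)C(C)(C)C)CC[C@H]1CB2C3CCCC2CCC3 | intermediate
11 | [(1R,2S,3R,4R)-4-[(tert-butyldimethylsilyl)oxy]-2,3-dimethyl-2-(3-methylbut-2-en-1-yl)cyclohexyl]methanol | CC(C)=CC[C@]1(C)[C@@H](C)[C@H](O[Si](C)(C)C(C)(C)C)CC[C@H]1CO | intermediate
12 | (1R,2R,3R,4R)-4-[(tert-butyldimethylsilyl)oxy]-2,3-dimethyl-2-(3-methylbut-2-en-1-yl)cyclohexane-1-carbaldehyde | CC(C)=CC[C@]1(C)[C@@H](C)[C@H](O[Si](C)(C)C(C)(C)C)CC[C@H]1C=O | intermediate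
13 | 1,3-dithiane | C1CSCSC1 | starting material
14 | 2-lithio-1,3-dithiane | [Li]C1SCCCS1 | intermediate
15 | (S)-[(1R,2R,3R,4R)-4-[(tert-butyldimethylsilyl)oxy]-2,3-dimethyl-2-(3-methylbut-2-en-1-yl)cyclohexyl](1,3-dithian-2-yl)methanol | CC(C)=CC[C@]1(C)[C@@H](C)[C@H](O[Si](C)(C)C(C)(C)C)CC[C@H]1[C@H](O)C2SCCCS2 | intermediate
16 | 2-{(S)-[(1R,2R,3R,4R)-4-[(tert-butyldimethylsilyl)oxy]-2,3-dimethyl-2-(3-methylbut-2-en-1-yl)cyclohexyl][(4-methoxyphenyl)methoxy]methyl}-1,3-dithiane | CC(C)=CC[C@]1(C)[C@@H](C)[C@H](O[Si](C)(C)C(C)(C)C)CC[C@H]1[C@H](OCc2ccc(OC)cc2)C3SCCCS3 | intermediate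
17 | (2S)-2-[(1R,2R,3R,4R)-4-[(tert-butyldimethylsilyl)oxy]-2,3-dimethyl-2-(3-methylbut-2-en-1-yl)cyclohexyl]-2-[(4-methoxyphenyl)methoxy]acetaldehyde | CC(C)=CC[C@]1(C)[C@@H](C)[C@H](O[Si](C)(C)C(C)(C)C)CC[C@H]1[C@H](OCc2ccc(OC)cc2)C=O | intermediate
18 | (1S,2R,3S,4aR,5R,6R,8aR)-6-[(tert-butyldimethylsilyl)oxy]-1-[(4-methoxyphenyl)methoxy]-4a,5-dimethyl-3-(prop-1-en-2-yl)decahydronaphthalen-2-ol | C=C(C)[C@@H]1C[C@]2(C)[C@@H](C)[C@H](O[Si](C)(C)C(C)(C)C)CC[C@H]2[C@H](OCc3ccc(OC)cc3)[C@@H]1O | intermediate
19 | (1S,2R,3S,4aR,5R,6R,8aR)-6-[(tert-butyldimethylsilyl)oxy]-4a,5-dimethyl-3-(prop-1-en-2-yl)decahydronaphthalene-1,2-diol | C=C(C)[C@@H]1C[C@]2(C)[C@@H](C)[C@H](O[Si](C)(C)C(C)(C)C)CC[C@H]2[C@H](O)[C@@H]1O | intermediate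
20 | (1S,2R,3S,4aR,5R,6R,8aR)-4a,5-dimethyl-3-(prop-1-en-2-yl)decahydronaphthalene-1,2,6-triol | C=C(C)[C@@H]1C[C@]2(C)[C@@H](C)[C@H](O)CC[C@H]2[C@H](O)[C@@H]1O | intermediate
21 | hex-2-ynoic acid | CCCC#CC(=O)O | starting material
22 | (1S,2R,3S,4aR,5R,6R,8aR)-2-hydroxy-4a,5-dimethyl-3-(prop-1-en-2-yl)decahydronaphthalene-1,6-diyl di(hex-2-ynoate) | C=C(C)[C@@H]1C[C@]2(C)[C@@H](C)[C@H](OC(=O)C#CCCC)CC[C@H]2[C@H](OC(=O)C#CCCC)[C@@H]1O | intermediate
23 | (1S,2R,3S,4aR,5R,6R,8aR)-2-hydroxy-4a,5-dimethyl-3-(prop-1-en-2-yl)decahydronaphthalene-1,6-diyl bis[(2Z)-hex-2-enoate] | C=C(C)[C@@H]1C[C@]2(C)[C@@H](C)[C@H](OC(=O)/C=C\CCC)CC[C@H]2[C@H](OC(=O)/C=C\CCC)[C@@H]1O | target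

## Step count and least certain steps

Total steps: 17. Longest linear sequence: 17 steps (1 → 23).

**Step 13 (key step).** The most likely failure is competition from the open, non-chelated transition state, which would erode the C8 configuration. Less likely are Lewis-acid loss of the 4-methoxybenzyl ether and ionic capture of the C11 cation instead of proton transfer. The fallback sets out from 18 as obtained, whatever its C8 composition. Oxidation with Dess–Martin periodinane (NaHCO3, CH2Cl2) converges both C8 epimers on the C8 ketone, (1S,3S,4aR,5R,6R,8aR)-6-[(tert-butyldimethylsilyl)oxy]-1-[(4-methoxyphenyl)methoxy]-4a,5-dimethyl-3-(prop-1-en-2-yl)octahydronaphthalen-2(1H)-one F1. Reduction with LiB(s-Bu)3H (THF, −78 °C) then delivers hydride along the equatorial trajectory, which gives the axial 8α alcohol and returns to 18. This replaces chelation control of C8 by steric approach control on the finished ring.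

**Step 6.** C-alkylation of the hindered, tetrasubstituted enolate 7 may be slow. Proton exchange with the product could then lead to alkylation at C1, and facial selectivity may be incomplete because attack anti to C15 is syn to the C3 silyloxy group. The fallback sets out from 6. Enolate 7, generated as in step 6, is trapped on oxygen with allyl chloroformate to give the enol carbonate (3R,4R)-4-[(tert-butyldimethylsilyl)oxy]-2,3-dimethylcyclohex-1-en-1-yl prop-2-en-1-yl carbonate F2. Pd(PPh3)4 (THF, rt) effects Tsuji decarboxylative allylation, regiospecific for C5, to (2R,3R,4R)-4-[(tert-butyldimethylsilyl)oxy]-2,3-dimethyl-2-(prop-2-en-1-yl)cyclohexan-1-one F3. Cross-metathesis of F3 with 2-methylbut-2-ene (second-generation Grubbs catalyst) converts allyl into prenyl and returns to 8.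

**Step 10.** Felkin–Anh control at C9 may be eroded, or the basic nucleophile may enolise aldehyde 12. The fallback sets out from 15 as a mixture of C9 epimers. Parikh–Doering oxidation (SO3·pyridine, DMSO, i-Pr2NEt) gives the acyl dithiane [(1R,2R,3R,4R)-4-[(tert-butyldimethylsilyl)oxy]-2,3-dimethyl-2-(3-methylbut-2-en-1-yl)cyclohexyl](1,3-dithian-2-yl)methanone F4. Reduction with BH3·SMe2 and the CBS oxazaborolidine enantiomer matched to the S carbinol returns to 15. The C9 centre is then set by the reagent at a C–O bond rather than by the substrate at a C–C bond.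

**Step 16.** Acylation may reach the axial O8 hydroxyl before O9 is fully esterified. The fallback sets out from 20. Bu2SnO (toluene, reflux, water removal) forms the 8,9-O-dibutylstannylene acetal of 20 F5. Hex-2-ynoyl chloride F6, made from 21 with oxalyl chloride and catalytic DMF, then acylates the equatorial oxygen of the cis-diol and gives the 9-monoester (1S,2R,3S,4aR,5R,6R,8aR)-2,6-dihydroxy-4a,5-dimethyl-3-(prop-1-en-2-yl)decahydronaphthalen-1-yl hex-2-ynoate F7. One further equivalent of 21 with DIC and DMAP esterifies the remaining equatorial O3 hydroxyl and returns to 22.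

## Further compounds

F1 | step 13 | (1S,3S,4aR,5R,6R,8aR)-6-[(tert-butyldimethylsilyl)oxy]-1-[(4-methoxyphenyl)methoxy]-4a,5-dimethyl-3-(prop-1-en-2-yl)octahydronaphthalen-2(1H)-one | C=C(C)[C@@H]1C[C@]2(C)[C@@H](C)[C@H](O[Si](C)(C)C(C)(C)C)CC[C@H]2[C@H](OCc3ccc(OC)cc3)C1=O
F2 | step 6 | (3R,4R)-4-[(tert-butyldimethylsilyl)oxy]-2,3-dimethylcyclohex-1-en-1-yl prop-2-en-1-yl carbonate | C=CCOC(=O)OC1=C(C)[C@@H](C)[C@H](O[Si](C)(C)C(C)(C)C)CC1
F3 | step 6 | (2R,3R,4R)-4-[(tert-butyldimethylsilyl)oxy]-2,3-dimethyl-2-(prop-2-en-1-yl)cyclohexan-1-one | C=CC[C@]1(C)[C@@H](C)[C@H](O[Si](C)(C)C(C)(C)C)CCC1=O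
F4 | step 10 | [(1R,2R,3R,4R)-4-[(tert-butyldimethylsilyl)oxy]-2,3-dimethyl-2-(3-methylbut-2-en-1-yl)cyclohexyl](1,3-dithian-2-yl)methanone | CC(C)=CC[C@]1(C)[C@@H](C)[C@H](O[Si](C)(C)C(C)(C)C)CC[C@H]1C(=O)C2SCCCS2
F5 | step 16 | 8,9-O-dibutylstannylene acetal of triol 20 (2,2-dibutyl-1,3,2-dioxastannolane fused at C8–C9, O3 free) | C=C(C)[C@@H]1C[C@]2(C)[C@@H](C)[C@H](O)CC[C@H]2[C@@H]3O[Sn](CCCC)(CCCC)O[C@H]13
F6 | step 16 | hex-2-ynoyl chloride | CCCC#CC(=O)Cl
F7 | step 16 | (1S,2R,3S,4aR,5R,6R,8aR)-2,6-dihydroxy-4a,5-dimethyl-3-(prop-1-en-2-yl)decahydronaphthalen-1-yl hex-2-ynoate | C=C(C)[C@@H]1C[C@]2(C)[C@@H](C)[C@H](O)CC[C@H]2[C@H](OC(=O)C#CCCC)[C@@H]1O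
A1 | alternative 1 | (3R,4R,7E)-4,9-bis[(tert-butyldimethylsilyl)oxy]-3-methyl-2-methylidenedeca-7,9-dienal | C=C(C=O)[C@@H](C)[C@H](O[Si](C)(C)C(C)(C)C)CC/C=C/C(O[Si](C)(C)C(C)(C)C)=C
A2 | alternative 1 | trans-fused 3α,8-bis[(tert-butyldimethylsilyl)oxy]-4β-methyl-5β-formyldecal-8-ene (eremophilane numbering) | C1C[C@]2(C=O)[C@@H](C)[C@H](O[Si](C)(C)C(C)(C)C)CC[C@H]2C=C1O[Si](C)(C)C(C)(C)C
A3 | alternative 2 | 2-methoxy-5-methylcyclohexa-2,5-diene-1,4-dione | COC1=CC(=O)C(C)=CC1=O
A4 | alternative 2 | (3Z)-3-[(trimethylsilyl)oxy]penta-1,3-diene | C=C/C(O[Si](C)(C)C)=C/C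
A5 | alternative 2 | cis-fused endo adduct, 8-methoxy-4,5-dimethyl-3-[(trimethylsilyl)oxy]decala-2,7-diene-6,9-dione with C14 and H10 cis and C15 trans to C14 (eremophilane numbering) | COC1=CC(=O)[C@]2(C)[C@H](C)C(O[Si](C)(C)C)=CC[C@@H]2C1=O
A6 | alternative 3 | 3α,9α-bis[(tert-butyldimethylsilyl)oxy]-4β-methyl-5,6-seco-11,12,13-trinoreremophila-5(14),6-dien-8-one (eremophilane numbering) | C=C1[C@@H](C)[C@H](O[Si](C)(C)C(C)(C)C)CC[C@H]1[C@H](O[Si](C)(C)C(C)(C)C)C(=O)C=C
A7 | alternative 3 | trans-fused 3α,9α-bis[(tert-butyldimethylsilyl)oxy]-4β,5β-dimethyldecalin-8-one (eremophilane numbering) | C1C[C@]2(C)[C@@H](C)[C@H](O[Si](C)(C)C(C)(C)C)CC[C@H]2[C@H](O[Si](C)(C)C(C)(C)C)C1=O
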